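**Strategy.** Ring B is disconnected completely. With the ether oxygen on C1', prenyl on C4', hydroxyl on C5' and carboxyl on C6', it is a resorcinol mono-aryl ether carrying prenyl ortho to the free hydroxyl. A vinylketene/ynol ether benzannulation gives exactly this pattern: it forms C5'–C6', C1'–C2' and C4'–C5' in one operation and leaves C6', between the two oxygens, as the only open ortho carbon for later carboxylation. The precursors are the protected ring A aryloxyacetylene, in which the crowded ether oxygen already sits on an sp carbon, and an (E)-dienyl diazomethyl ketone that supplies C2'–C5' and the prenyl chain after photochemical Wolff rearrangement.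

Key step: step 10

Remarks on the chemistry
- Numbering: ring A has C1 (CH2OAc), C3 (CH3), C5 (OH), C6 (O-aryl); ring B has C1' (ether O), C4' (prenyl), C5' (OH), C6' (CO2H).
- The target has no stereocentre and no stereogenic double bond, so no stereocontrol is needed. The E geometry of the enone intermediates is the only stereo-element and it vanishes on aromatisation.
- A prenyl nucleophile joined to C4 of a 4-halocrotonate would give a 7-methylocta-2,6-dienoyl chain, one CH2 too long, and hence a homoprenyl group at C4'. The diazo ketone required is the skipped diene 1-diazo-7-methylocta-3,6-dien-2-one; it is built here from 4-methylpent-3-en-1-ol and made by diazo transfer, not from an enoyl chloride and diazomethane.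
- Aldehyde 3 is also believed to be a catalogue compound; buying it would shorten the linear sequence by one step.

**Route**

Step 1
Reactants: 1 2-methoxy-4-methylphenol (creosol)
Product: 3 2-hydroxy-3-methoxy-5-methylbenzaldehyde, via salicyl alcohol 2 (not isolated)
Conditions: MgCl2, Et3N, (CH2O)n, MeCN, reflux; aq. HCl
Reagents that add atoms: paraformaldehyde (formaldehyde unit), C=O
Why: Casnati–Skattebøl ortho-formylation, in which the magnesium phenoxide delivers formaldehyde to the only free ortho carbon of creosol and the benzylic magnesium alkoxide of 2 is oxidised by a second formaldehyde through hydride transfer, so neither para nor double formylation is expected.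

Step 2
Reactants: 3 2-hydroxy-3-methoxy-5-methylbenzaldehyde
Product: 4 2,3-dihydroxy-5-methylbenzaldehyde
Conditions: BBr3, CH2Cl2, −78 °C → rt; H2O
Reagents that add atoms: none
Why: Lewis acid ether cleavage, BBr3 complexing the methoxy oxygen and bromide attacking the methyl group by SN2, a standard way from o-vanillin-type aldehydes to 2,3-dihydroxybenzaldehydes that leaves formyl and ring methyl untouched.

Step 3
Reactants: 4 2,3-dihydroxy-5-methylbenzaldehyde
Product: 5 2-hydroxy-3-(methoxymethoxy)-5-methylbenzaldehyde
Conditions: NaH (2.1 equiv), DMF, 0 °C; MOMCl (1.0 equiv), 0 °C → rt; aq. NH4Cl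
Reagents that add atoms: chloromethyl methyl ether, COCCl
Why: Williamson-type alkylation of the dianion, in which the C3 phenoxide, neither conjugated with nor chelated to the formyl group, is the more nucleophilic oxygen and takes the single equivalent of MOMCl while the C2 oxygen stays free.

Step 4
Reactants: 5 2-hydroxy-3-(methoxymethoxy)-5-methylbenzaldehyde
Product: 6 2-(hydroxymethyl)-6-(methoxymethoxy)-4-methylphenol
Conditions: NaBH4, MeOH, 0 °C
Reagents that add atoms: none
Why: Borohydride 1,2-reduction of the aldehyde, which touches neither the acetal nor the arene and is kept cold and worked up near neutral so that the salicyl alcohol does not form a quinone methide.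

Step 5
Reactants: 6 2-(hydroxymethyl)-6-(methoxymethoxy)-4-methylphenol
Product: 7 2-{[(tert-butyldimethylsilyl)oxy]methyl}-6-(methoxymethoxy)-4-methylphenol
Conditions: TBSCl (1.05 equiv), imidazole, CH2Cl2, 0 °C
Reagents that add atoms: tert-butyldimethylsilyl chloride, CC(C)(C)[Si](C)(C)Cl
Why: Imidazole-promoted silylation is much faster at the primary benzylic hydroxyl than at the phenol flanked by two ortho substituents, and any aryl silyl ether formed would be cleaved again by the carbonate of the next step.

Step 6
Reactants: 7 2-{[(tert-butyldimethylsilyl)oxy]methyl}-6-(methoxymethoxy)-4-methylphenol; 8 trichloroethylene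
Product: 10 tert-butyl[(2-{[(E)-1,2-dichloroethenyl]oxy}-3-(methoxymethoxy)-5-methylphenyl)methoxy]dimethylsilane, via dichloroacetylene 9 (not isolated)
Conditions: K2CO3, DMF, 70 °C
Reagents that add atoms: none
Why: Known aryl dichlorovinyl ether synthesis, carbonate eliminating HCl from 8 to dichloroacetylene 9 and the phenoxide adding to it in anti fashion to give the (E)-1,2-dichlorovinyl ether, with the alkyl silyl ether and the acetal inert to K2CO3/DMF.

Step 7
Reactants: 10 the (E)-1,2-dichlorovinyl ether
Product: 13 tert-butyl{[2-(ethynyloxy)-3-(methoxymethoxy)-5-methylphenyl]methoxy}dimethylsilane (ring A aryloxyacetylene), via chloroethynyl ether 11 (not isolated), via lithium aryloxyacetylide 12 (not isolated)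
Conditions: n-BuLi (2.5 equiv), Et2O, −78 → −40 °C; H2O, −78 °C → rt; used promptly
Reagents that add atoms: none
Why: Greene-type ynol ether synthesis, n-BuLi removing the vinyl proton to trigger β-elimination to chloroalkyne 11 and then exchanging chlorine for lithium to give acetylide 12, which water protonates; at −78 °C neither MOM-directed ring lithiation nor attack on silicon should compete.

Step 8
Reactants: 14 4-methylpent-3-en-1-ol; 15 1-(triphenylphosphoranylidene)propan-2-one
Product: 17 (3E)-7-methylocta-3,6-dien-2-one, via 4-methylpent-3-enal 16 (not isolated)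
Conditions: Dess–Martin periodinane, NaHCO3, CH2Cl2, 0 °C → rt; then 15, rt
Reagents that add atoms: none
Why: Dess–Martin oxidation followed in the same flask by a Wittig reaction with the stabilised ylide, which should give the E enone and avoids isolating the volatile β,γ-unsaturated aldehyde 16 that could slip into conjugation.

Step 9
Reactants: 17 (3E)-7-methylocta-3,6-dien-2-one
Product: 19 (3E)-1-diazo-7-methylocta-3,6-dien-2-one, via trifluoroacetyl diketone 18 (not isolated)
Conditions: LiHMDS, THF, −78 °C; CF3CO2CH2CF3; aq. HCl; then 4-acetamidobenzenesulfonyl azide, Et3N, H2O (1 equiv), MeCN, rt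
Reagents that add atoms: 4-acetamidobenzenesulfonyl azide, CC(=O)Nc1ccc(cc1)S(=O)(=O)N=[N+]=[N-]; 2,2,2-trifluoroethyl trifluoroacetate, O=C(OCC(F)(F)F)C(F)(F)F (its atoms remain only in 18)
Why: Danheiser detrifluoroacetylative diazo transfer, kinetic deprotonation at the methyl group and trifluoroacetylation giving the activated 1,3-diketone 18, which takes up the diazo group from the sulfonyl azide and loses the trifluoroacetyl group as the N-sulfonyl amide, a route that avoids an enoyl chloride and diazomethane, which would add across the conjugated C=C bond.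

Step 10
Reactants: 13 ring A aryloxyacetylene; 19 (3E)-1-diazo-7-methylocta-3,6-dien-2-one (1.5–2 equiv)
Product: 24 5-[2-{[(tert-butyldimethylsilyl)oxy]methyl}-6-(methoxymethoxy)-4-methylphenoxy]-2-(3-methylbut-2-en-1-yl)phenol, via vinylketene 20 (not isolated), via cyclobutenone 21 (not isolated), via dienylketene 22 (not isolated), via cyclohexadienone 23 (not isolated)
Conditions: hν (300 nm), ClCH2CH2Cl, rt; then 80 °C; then K2CO3, MeOH, rt
Reagents that add atoms: none
Why: Danheiser benzannulation in its photochemical Wolff variant: irradiation of 19 expels N2 and the dienyl group shifts to the diazo carbon (creating C2'–C3') to give vinylketene 20, which undergoes a [2+2] cycloaddition with ynol ether 13 to give 3-aryloxy-4-vinylcyclobutenone 21 (C5'–C6' and C1'–C2'). Thermal 4π electrocyclic opening of 21 gives dienylketene 22, and ring B closes by a thermal 6π electrocyclisation (C4'–C5') to dienone 23, which tautomerises to phenol 24. The closest precedent is the benzannulation of alkoxy- and siloxyacetylenes with α,β-unsaturated α'-diazo ketones. No stereocentre is created, because the sp3 carbons of 21 and 23 are lost on aromatisation. The selectivity needed is the regiochemistry of the [2+2], secured by the polarisation of the ynol ether, whose terminal CH carbon is nucleophilic and bonds to the ketene carbonyl carbon, which places aryloxy meta and prenyl ortho to the new hydroxyl. The electron-rich alkyne should intercept the ketene faster than the isolated trisubstituted alkene does, and the carbonate/methanol treatment cleaves any aryl ester formed from 24 and excess ketene.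

Step 11
Reactants: 24 the 3-aryloxy-6-prenylphenol
Product: 26 6-[2-{[(tert-butyldimethylsilyl)oxy]methyl}-6-(methoxymethoxy)-4-methylphenoxy]-2-hydroxy-3-(3-methylbut-2-en-1-yl)benzaldehyde, via hydroxymethyl phenol 25 (not isolated)
Conditions: MgCl2, Et3N, (CH2O)n, THF, reflux; aq. HCl (cold, brief)
Reagents that add atoms: paraformaldehyde (formaldehyde unit), C=O
Why: Casnati–Skattebøl ortho-formylation again, the magnesium phenoxide of 24 delivering formaldehyde to C6', the only ortho carbon left because C4' carries prenyl, with hydroxymethyl compound 25 oxidised in situ by a second formaldehyde and the silyl ether and acetal stable to MgCl2/Et3N.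

Step 12
Reactants: 26 the salicylaldehyde
Product: 27 6-[2-{[(tert-butyldimethylsilyl)oxy]methyl}-6-(methoxymethoxy)-4-methylphenoxy]-2-hydroxy-3-(3-methylbut-2-en-1-yl)benzoic acid
Conditions: NaClO2, NaH2PO4, 2-methyl-2-butene (large excess), t-BuOH/THF/H2O, 0 °C → rt
Reagents that add atoms: sodium chlorite, [Na+].[O-]Cl=O
Why: Pinnick (Lindgren) oxidation, chlorite converting the aldehyde into the acid under buffered conditions while the large excess of 2-methyl-2-butene scavenges hypochlorous acid before it can reach the prenyl double bond or the electron-rich rings, and pH ≈ 4 spares the silyl ether and the acetal.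

Step 13
Reactants: 27 the protected salicylic acid
Product: 28 2-hydroxy-6-[2-hydroxy-6-(hydroxymethyl)-4-methylphenoxy]-3-(3-methylbut-2-en-1-yl)benzoic acid (the 7-O-deacetyl compound)
Conditions: 3 M aq. HCl, THF, rt → 40 °C
Reagents that add atoms: none
Why: Acid hydrolysis cleaves the primary silyl ether and the aryl methoxymethyl acetal in one operation, and dilute aqueous acid in THF at mild temperature without an alcohol cosolvent should avoid esterification, benzylic ether formation and chroman formation from the ortho-prenyl phenol.

Step 14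
Reactants: 28 the triol acid
Product: 29 7-O-acetylsecopenicillide C
Conditions: Novozym 435 (immobilised Candida antarctica lipase B), vinyl acetate, THF/MTBE, 35 °C
Reagents that add atoms: vinyl acetate, C=COC(C)=O
Why: Lipase-catalysed irreversible transesterification, the acetyl-enzyme being transferred to primary alcohols but not to phenols or carboxylic acids and vinyl acetate leaving only acetaldehyde, so the benzylic hydroxyl should be acetylated chemoselectively.

**Compound list**

1 | 2-methoxy-4-methylphenol (creosol) | COc1cc(C)ccc1O | starting material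
2 | 2-(hydroxymethyl)-6-methoxy-4-methylphenol (present as magnesium alkoxide) | COc1cc(C)cc(CO)c1O | intermediate (not isolated)
3 | 2-hydroxy-3-methoxy-5-methylbenzaldehyde | COc1cc(C)cc(C=O)c1O | intermediate
4 | 2,3-dihydroxy-5-methylbenzaldehyde | Cc1cc(O)c(O)c(C=O)c1 | intermediate
5 | 2-hydroxy-3-(methoxymethoxy)-5-methylbenzaldehyde | COCOc1cc(C)cc(C=O)c1O | intermediate
6 | 2-(hydroxymethyl)-6-(methoxymethoxy)-4-methylphenol | COCOc1cc(C)cc(CO)c1O | intermediate
7 | 2-{[(tert-butyldimethylsilyl)oxy]methyl}-6-(methoxymethoxy)-4-methylphenol | COCOc1cc(C)cc(CO[Si](C)(C)C(C)(C)C)c1O | intermediate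
8 | trichloroethylene | ClC=C(Cl)Cl | starting material
9 | dichloroacetylene | ClC#CCl | intermediate (not isolated)
10 | tert-butyl[(2-{[(E)-1,2-dichloroethenyl]oxy}-3-(methoxymethoxy)-5-methylphenyl)methoxy]dimethylsilane | COCOc1cc(C)cc(CO[Si](C)(C)C(C)(C)C)c1O/C(Cl)=C\Cl | intermediate
11 | tert-butyl{[2-(chloroethynyloxy)-3-(methoxymethoxy)-5-methylphenyl]methoxy}dimethylsilane | ClC#COc1c(CO[Si](C)(C)C(C)(C)C)cc(C)cc1OCOC | intermediate (not isolated)
12 | lithium acetylide of 13 | [Li]C#COc1c(CO[Si](C)(C)C(C)(C)C)cc(C)cc1OCOC | intermediate (not isolated)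
13 | tert-butyl{[2-(ethynyloxy)-3-(methoxymethoxy)-5-methylphenyl]methoxy}dimethylsilane (ring A aryloxyacetylene) | C#COc1c(CO[Si](C)(C)C(C)(C)C)cc(C)cc1OCOC | intermediate
14 | 4-methylpent-3-en-1-ol | CC(C)=CCCO | starting material
15 | 1-(triphenylphosphoranylidene)propan-2-one | CC(=O)C=P(c1ccccc1)(c1ccccc1)c1ccccc1 | starting material
16 | 4-methylpent-3-enal | CC(C)=CCC=O | intermediate (not isolated)
17 | (3E)-7-methylocta-3,6-dien-2-one | CC(=O)/C=C/CC=C(C)C | intermediate
18 | (5E)-1,1,1-trifluoro-9-methyldeca-5,8-diene-2,4-dione | O=C(CC(=O)C(F)(F)F)/C=C/CC=C(C)C | intermediate (not isolated)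
19 | (3E)-1-diazo-7-methylocta-3,6-dien-2-one | [N-]=[N+]=CC(=O)/C=C/CC=C(C)C | intermediate
20 | (3E)-7-methylocta-1,3,6-trien-1-one (vinylketene) | O=C=C/C=C/CC=C(C)C | intermediate (not isolated)
21 | 3-aryloxy-4-[(1E)-5-methylhexa-1,4-dien-1-yl]cyclobut-2-en-1-one, racemic at C4 (aryl = protected ring A) | O=C1C=C(Oc2c(CO[Si](C)(C)C(C)(C)C)cc(C)cc2OCOC)C1/C=C/CC=C(C)C | intermediate (not isolated)
22 | (3E,5E)-3-aryloxy-9-methyldeca-1,3,5,8-tetraen-1-one, ketene carbon and C5 cis (dienylketene) | O=C=C\C(Oc1c(CO[Si](C)(C)C(C)(C)C)cc(C)cc1OCOC)=C/C=C/CC=C(C)C | intermediate (not isolated)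
23 | 3-aryloxy-6-(3-methylbut-2-en-1-yl)cyclohexa-2,4-dien-1-one, racemic at C6 | O=C1C=C(Oc2c(CO[Si](C)(C)C(C)(C)C)cc(C)cc2OCOC)C=CC1CC=C(C)C | intermediate (not isolated)
24 | 5-[2-{[(tert-butyldimethylsilyl)oxy]methyl}-6-(methoxymethoxy)-4-methylphenoxy]-2-(3-methylbut-2-en-1-yl)phenol | CC(C)=CCc1ccc(Oc2c(CO[Si](C)(C)C(C)(C)C)cc(C)cc2OCOC)cc1O | intermediate
25 | 2-(hydroxymethyl) derivative of 24 at C6' (present as magnesium alkoxide) | CC(C)=CCc1ccc(Oc2c(CO[Si](C)(C)C(C)(C)C)cc(C)cc2OCOC)c(CO)c1O | intermediate (not isolated)
26 | 6-[2-{[(tert-butyldimethylsilyl)oxy]methyl}-6-(methoxymethoxy)-4-methylphenoxy]-2-hydroxy-3-(3-methylbut-2-en-1-yl)benzaldehyde | CC(C)=CCc1ccc(Oc2c(CO[Si](C)(C)C(C)(C)C)cc(C)cc2OCOC)c(C=O)c1O | intermediate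
27 | 6-[2-{[(tert-butyldimethylsilyl)oxy]methyl}-6-(methoxymethoxy)-4-methylphenoxy]-2-hydroxy-3-(3-methylbut-2-en-1-yl)benzoic acid | CC(C)=CCc1ccc(Oc2c(CO[Si](C)(C)C(C)(C)C)cc(C)cc2OCOC)c(C(=O)O)c1O | intermediate
28 | 2-hydroxy-6-[2-hydroxy-6-(hydroxymethyl)-4-methylphenoxy]-3-(3-methylbut-2-en-1-yl)benzoic acid | CC(C)=CCc1ccc(Oc2c(CO)cc(C)cc2O)c(C(=O)O)c1O | intermediate
29 | 7-O-acetylsecopenicillide C | CC(=O)OCc1cc(C)cc(O)c1Oc1ccc(CC=C(C)C)c(O)c1C(=O)O | target

**Step count.** Total: 14 steps. Longest linear sequence: 12 steps (steps 1–7, then 10–14); the diazo ketone branch is 2 steps.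

**Steps most likely to fail**

Step 10. The aryl ynol ether is less electron-rich than an alkyl ynol ether and absorbs light itself. It may therefore be lost to photodecomposition, or the ketene may dimerise or acylate the product phenol faster than it undergoes cycloaddition. Fallback, from 7 back to 24, by a classical copper-catalysed diaryl ether synthesis: sodium 3-iodophenoxide would be C-prenylated at the free ortho carbon para to iodine (NaH, prenyl bromide, toluene) to give 5-iodo-2-(3-methylbut-2-en-1-yl)phenol F1. O-Allylation (allyl bromide, K2CO3, acetone) would give 4-iodo-1-(3-methylbut-2-en-1-yl)-2-(prop-2-en-1-yloxy)benzene F2. Ullmann coupling of F2 with phenol 7 (CuI, picolinic acid, K3PO4, DMSO, 90 °C) should give the allyl-protected diaryl ether F3, and Pd(PPh3)4/morpholine in THF would remove the allyl group and return 24.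

Step 11. Carbon–carbon bond formation may be slow at the ortho carbon wedged between the hydroxyl and the bulky aryloxy group, so that the phenol is recovered or O-alkylated by formaldehyde instead. Fallback, from 24 back to 28, by directed ortho-metalation: 24 would be converted (MOMCl, i-Pr2NEt, CH2Cl2) into the ring B methoxymethyl ether of 24 F4. Lithiation between the two ring B oxygens (n-BuLi, TMEDA, THF, −78 → −20 °C) and a CO2 quench should give 6-aryloxy-2-(methoxymethoxy)-3-(3-methylbut-2-en-1-yl)benzoic acid F5 directly, without an aldehyde or a chlorite oxidation. The acid hydrolysis of step 13 then removes the silyl group and both acetals and rejoins the route at 28.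

Step 14. The acylation may fail to discriminate between the benzylic and the phenolic hydroxyls, or acyl transfer to the ortho-flanked benzylic alcohol may be too slow in the enzyme pocket. Fallback, from 28 back to 29, by over-acetylation and selective unmasking: Ac2O/pyridine/DMAP, with an aqueous work-up that hydrolyses the mixed anhydride, would give the triacetate acid F6. NH4OAc in aqueous MeOH at rt should then cleave the two aryl acetates, which are far more labile than the benzylic acetate, and deliver 29.

**Further compounds**

F1 | step 10 | 5-iodo-2-(3-methylbut-2-en-1-yl)phenol | CC(C)=CCc1ccc(I)cc1O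
F2 | step 10 | 4-iodo-1-(3-methylbut-2-en-1-yl)-2-(prop-2-en-1-yloxy)benzene | C=CCOc1cc(I)ccc1CC=C(C)C
F3 | step 10 | tert-butyl{[3-(methoxymethoxy)-5-methyl-2-[4-(3-methylbut-2-en-1-yl)-3-(prop-2-en-1-yloxy)phenoxy]phenyl]methoxy}dimethylsilane | C=CCOc1cc(Oc2c(CO[Si](C)(C)C(C)(C)C)cc(C)cc2OCOC)ccc1CC=C(C)C
F4 | step 11 | tert-butyl{[3-(methoxymethoxy)-2-[3-(methoxymethoxy)-4-(3-methylbut-2-en-1-yl)phenoxy]-5-methylphenyl]methoxy}dimethylsilane | CC(C)=CCc1ccc(Oc2c(CO[Si](C)(C)C(C)(C)C)cc(C)cc2OCOC)cc1OCOC
F5 | step 11 | 6-[2-{[(tert-butyldimethylsilyl)oxy]methyl}-6-(methoxymethoxy)-4-methylphenoxy]-2-(methoxymethoxy)-3-(3-methylbut-2-en-1-yl)benzoic acid | CC(C)=CCc1ccc(Oc2c(CO[Si](C)(C)C(C)(C)C)cc(C)cc2OCOC)c(C(=O)O)c1OCOC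
F6 | step 14 | 2-acetoxy-6-[2-acetoxy-6-(acetoxymethyl)-4-methylphenoxy]-3-(3-methylbut-2-en-1-yl)benzoic acid | CC(=O)OCc1cc(C)cc(OC(C)=O)c1Oc1ccc(CC=C(C)C)c(OC(C)=O)c1C(=O)O
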